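## Structural features

The target is a (2S)-flavanone: a benzene ring A fused to a dihydropyranone ring C (chroman-4-one), with a 4-hydroxyphenyl ring B on C2. Ring A is fully substituted: C4a carries the C4 ketone, C5 a free hydroxyl hydrogen-bonded to that ketone, C6 and C7 methoxy groups, C8 a 3-methylbut-2-enyl (prenyl) chain and C8a the ring oxygen O1. C2 is the only stereocentre, with no second centre next to it; it is benzylic, bears O1 and lies β to the ketone, so base can erase it by E1cB opening of ring C to the chalcone and acid by benzylic ionisation, both helped by a free 4'-hydroxyl. The fragile groups are the trisubstituted prenyl alkene (acids, hydrogenation, electrophilic oxidants), the electron-rich phenols and the β-aryloxy ketone. The real difficulty is the hexasubstituted ring A, where three neighbouring oxygens must end up differentiated (5-OH against 6- and 7-OMe) beside a C-prenyl group while the lone C2 centre is kept. The key step uses the fact that O1 sits on C8a: once the C5/C6 oxygens are raised to an ortho-quinone, C8a is the β-carbon of both the C5 carbonyl and the C4 ketone and is within reach of an oxygen on C2, so ring C can be closed through the O1–C8a bond by conjugate addition of an aldol hydroxyl. The catechol left at C5/C6 by that closure has one chelated and one free hydroxyl, which lets the 6-OMe be placed last.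

## Logic of the disconnections

17 ⇒ 16. The acyl–oxygen bond of the 4'-acetate is cut. A free 4'-phenol would make C2 easy to racemise and would compete in methylation and in anodic oxidation, so it stays masked until the end. Nothing is gained in skeleton, but every earlier step works on a deactivated ring B. The forward step must cleave an aryl ester near neutral pH so that ring C stays closed.

16 ⇒ 15. The O6–CH3 bond is cut. This leaves a C5/C6 catechol, which is exactly what the oxidative ring closure delivers, so O5 and O6 need not be told apart earlier. The forward step must methylate the free 6-OH and leave the chelated 5-OH, without base.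

15 ⇒ 12 (through 13 and 14). The O1–C8a bond is cut. At the quinone level 13, C8a is doubly activated and the C2 oxygen can reach it. Ring C is opened, ring A drops to an acyl catechol with one free C–H, and C2 becomes an acyclic carbinol. The forward step must oxidise only the catechol, close at C8a faster than 13 is diverted, and return over-oxidised 14 to 15.

12 ⇒ 11. Two aryl O–Si bonds are cut. The catechol cannot be carried free through enolate chemistry, and silyl ethers come off without acid or base. The forward step must spare the acetate, the β-hydroxy ketone and the alkene.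

11 ⇒ 8 + 9 (through 10). The bond between the carbinol carbon and the adjacent CH2 is cut. This is the most simplifying cut of the route: it divides the molecule into a ring A enol silane and a ring B aldehyde and makes the synthesis convergent. The forward step must add to the Si face of 9 with high selectivity.

8 ⇒ 7. Three O–Si bonds are cut, two on the catechol and one on the enol. One reagent installs all three, so protection and enolate activation are a single operation.

7 ⇒ 5 (through 6). The O4–CH3 bond (acetophenone numbering) is cut. O4 has to be free in 5 because it anchored the prenyl transfer. The forward step must methylate O4 in the presence of O2 and O3.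

5 ⇒ 4. The ring C5–CH2 bond of the prenyl group is cut, as the retron of a [3,3] shift from oxygen to carbon. A difficult aryl–alkyl C–C bond is traded for an O–C bond. The forward step can only migrate to C5, the one free ortho position.

4 ⇒ 3. The terminal alkene is traced to a terminal alkyne, because tertiary allyl aryl ethers are best reached from the propargylic chloride. The forward step must stop at the alkene.

3 ⇒ 1 + 2. The O4–C bond is cut, giving two purchasable compounds. The forward step must alkylate one of three hydroxyls, the one para to the acetyl group.

## Other disconnections considered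

Alternative 1: The cut removes O1–C2 and C3–C4 together, leaving 2-hydroxy-4,5,6-trimethoxybenzaldehyde A1 and 4-acetoxystyrene A2. In the forward sense a confined chiral Brønsted acid would convert A1, with an orthoformate as methoxy source, into an O-methylated ortho-quinone methide cation. This should add A2 in a [4+2] cycloaddition to give the (2S,4S)-2,4-cis-4-methoxyflavan A3.
- In its favour: it is the most convergent plan, it closes ring C and sets C2 by catalyst control in one step from two simple arenes, and ring A arrives with O1 already on C8a, so no polarity reversal is needed. On convergence and on directness of ring C construction it is better than the chosen plan, and its key step stands on closer precedent than 12 → 15.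
- Against it here: A3 is at the ether level at C4 and has no prenyl group. C4 would have to be oxidised to the ketone, C8 prenylated on a compound with two acid-labile benzylic ethers, and O5 demethylated selectively, before the acetate is removed. The trimethoxy-substituted quinone methide is strongly stabilised while the acetoxy-substituted styrene is only a modest nucleophile, a poor electronic match. The C4 centre is built only to be destroyed.
- Comparison: the two plans are equal in resting on one catalytic asymmetric step for C2. The chosen plan has the ketone, the prenyl group and the O5/O6 distinction in place when 15 forms and needs two more steps; A3 would need about five.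

Alternative 2: The cut is the C3–C4 bond, taken as a C3=C4 alkene. The precursor is the (S)-1-arylallyl aryl ether A4, with a vinyl group on C2 and a 1-(tert-butyldimethylsilyloxy)vinyl group on C4a. Second-generation Grubbs catalyst would close ring C with loss of a volatile alkene to the 4-silyloxy-2H-chromene A5, whose hydrolysis gives the ketone.
- In its favour: the conditions are neutral, no bond to C2 is made or broken during ring closure, and C4 reaches the ketone level by simple hydrolysis. In mildness toward the stereocentre during ring closure it is at least the equal of the chosen plan, which exposes C2 to an electrophilic quinone.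
- Against it here: metathesis of a 1,1-disubstituted silyl enol ether is slow, and the prenyl alkene on C8 is a competing partner (a six-membered carbocycle with the enol ether, a seven-membered ring with the C2 vinyl). A4 needs an enantioselective O-allylation of a phenol flanked on both sides, and the resulting ether can ionise to a cation stabilised by the 4-silyloxyphenyl ring. After A5, enol ether hydrolysis, selective O5 demethylation and desilylation are still required.
- Comparison: the length is similar and the steps after ring closure are two to three against two. The precursor is harder to reach because the C2–O bond must be made on the most hindered oxygen, whereas in the chosen plan it is made as a simple aldol hydroxyl. The prenyl group must survive an alkene-reactive catalyst, whereas the anode discriminates by potential.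

Alternative 3: The cut is C4–C4a. The precursor is (3S)-3-(4-acetoxyphenyl)-3-[3,4,5-trimethoxy-2-(3-methylbut-2-enyl)phenoxy]propanoic acid A6. Its acid chloride or trifluoroacetic mixed anhydride would acylate the single free ring A carbon under SnCl4 at low temperature to give the trimethoxyflavanone A7.
- In its favour: intramolecular Friedel–Crafts acylation to chroman-4-ones is long-established, the regiochemistry cannot go wrong because only one activated aromatic C–H is present, and A7 is two steps from 17. On precedent this plan is clearly better than the chosen one; on steps after ring closure it is equal.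
- Against it here: the acylating carbon lies β to a benzylic aryloxy group, so β-elimination and ionisation at C2 threaten the stereocentre. SnCl4 and the protic acid it generates can add to or cyclise the prenyl alkene. A6 needs a stereospecific C–O bond between a hindered ortho-prenyl phenol and a secondary benzylic carbon (Mitsunobu inversion, prone to elimination and partial loss of configuration), and the later BCl3 demethylation meets the prenyl group again.
- Comparison: the overall length is about the same. The alternative has the safer ring closure in terms of precedent but two stages at which C2 can be lost. The chosen plan forms the C2–O bond once and never breaks it, and uses no strong Lewis acid once the prenyl group is present.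

Key step: step 8

Remarks on the chemistry:
- Ring positions of 13–17 are cited in flavanone numbering (O1, C2, C3, C4, C4a, C5–C8, C8a). The ring A pattern of 12 (acyl on C1, OH on C2 and C3, OMe on C4, prenyl on C5, H on C6) maps onto C4a, C5, C6, C7, C8 and C8a of 15.
- The descriptor is (S) both for the carbinol carbon of 10–13 and for C2 of 14–17, because O > aryl > CH2 > H holds before and after ring closure.
- Assumption: the (S,S)-bisphosphoramide of step 6 is taken as the enantiomer that directs addition to the Si face of 9; if the sense is opposite, the (R,R)-catalyst is used with no other change. The catalyst consists of two cyclic phosphoramides derived from N,N'-dimethyl-1,1'-binaphthyl-2,2'-diamine, joined by an N,N'-dimethylpentane-1,5-diamine linker.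

## Route

Step 1
Reactants: 1 gallacetophenone (1-(2,3,4-trihydroxyphenyl)ethanone); 2 3-chloro-3-methylbut-1-yne
Product: 3 1-[2,3-dihydroxy-4-(2-methylbut-3-yn-2-yloxy)phenyl]ethanone
Conditions: DBU (1.1 equiv), CuCl2·2H2O (1 mol%), MeCN, 0 °C, Ar
Reagents that add atoms: none
Why: Copper-catalysed propargylic etherification of a phenoxide with a tertiary propargylic chloride; one equivalent of DBU ionises only the 4-OH, the most acidic hydroxyl because it is para to the acetyl group, while the 2-OH is tied up in a hydrogen bond to the carbonyl and the 3-OH is the least acidic and flanked on both sides.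

Step 2
Reactants: 3 1-[2,3-dihydroxy-4-(2-methylbut-3-yn-2-yloxy)phenyl]ethanone
Product: 4 1-[2,3-dihydroxy-4-(2-methylbut-3-en-2-yloxy)phenyl]ethanone
Conditions: H2 (1 atm), Pd/CaCO3–Pb(OAc)2 (Lindlar catalyst), quinoline, EtOAc, rt
Reagents that add atoms: none
Why: Lindlar semi-hydrogenation of a terminal alkyne stops at the terminal alkene when hydrogen uptake is metered, with no alkene geometry at stake and no reduction of the aryl ketone; reducing before heating avoids the propargyl route to a 2,2-dimethylchromene.

Step 3
Reactants: 4 1-[2,3-dihydroxy-4-(2-methylbut-3-en-2-yloxy)phenyl]ethanone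
Product: 5 1-[2,3,4-trihydroxy-5-(3-methylbut-2-enyl)phenyl]ethanone
Conditions: N,N-diethylaniline, 130 °C, Ar
Reagents that add atoms: none
Why: Aromatic Claisen rearrangement: the [3,3] shift can only go to C5, the one free ortho position, and delivers the group with allylic transposition as the linear prenyl substituent, followed by tautomerisation to the phenol; the gem-dimethyl group lowers the temperature needed and the amine solvent suppresses acid-promoted chroman formation.

Step 4
Reactants: 5 1-[2,3,4-trihydroxy-5-(3-methylbut-2-enyl)phenyl]ethanone
Product: 7 1-[2,3-dihydroxy-4-methoxy-5-(3-methylbut-2-enyl)phenyl]ethanone, via 2,3-O-borate complex 6 (not isolated)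
Conditions: Na2B4O7·10H2O, H2O/THF, rt; Me2SO4 and aq. NaOH added together, rt; then 2 M HCl
Reagents that add atoms: dimethyl sulfate COS(=O)(=O)OC
Why: Borate-masked Williamson methylation: the O2/O3 pair is held as the cyclic borate 6, so only the 4-phenoxide is methylated (the isomeric O3/O4 borate exposes only the chelated, unreactive 2-OH), and acidification releases the catechol; the borate also shields the catechol from autoxidation in base.

Step 5
Reactants: 7 1-[2,3-dihydroxy-4-methoxy-5-(3-methylbut-2-enyl)phenyl]ethanone
Product: 8 tert-butyl-[1-[2,3-bis(tert-butyldimethylsilyloxy)-4-methoxy-5-(3-methylbut-2-enyl)phenyl]ethenyloxy]dimethylsilane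
Conditions: TBSOTf (3.5 equiv), Et3N (6 equiv), CH2Cl2, 0 °C to rt
Reagents that add atoms: tert-butyldimethylsilyl trifluoromethanesulfonate CC(C)(C)[Si](C)(C)OS(=O)(=O)C(F)(F)F
Why: Silyl triflate with triethylamine silylates both phenols, the chelated one included, and in the same operation converts the methyl ketone into its only possible enol silane (soft enolisation), so catechol protection and enolate activation cost one step.

Step 6
Reactants: 8 tert-butyl-[1-[2,3-bis(tert-butyldimethylsilyloxy)-4-methoxy-5-(3-methylbut-2-enyl)phenyl]ethenyloxy]dimethylsilane; 9 4-acetoxybenzaldehyde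
Product: 11 (3S)-3-(4-acetoxyphenyl)-1-[2,3-bis(tert-butyldimethylsilyloxy)-4-methoxy-5-(3-methylbut-2-enyl)phenyl]-3-hydroxypropan-1-one, via trichlorosilyl aldolate 10 (not isolated)
Conditions: SiCl4 (1.5 equiv), (S,S)-bisphosphoramide (5 mol%), i-Pr2NEt (10 mol%), CH2Cl2, −78 °C; aq. NaHCO3
Reagents that add atoms: none
Why: Catalytic enantioselective Mukaiyama aldol addition by Lewis-base activation of SiCl4: the chiral phosphoramide-bound trichlorosilyl cation binds aldehyde 9 and the enol silane adds through an open transition state to the Si face, which sets the (S) carbinol centre; aromatic aldehydes with methyl-ketone enol silanes are the substrate class this system suits best, and the aryl silyl ethers, the acetate and the alkene should be inert to SiCl4 at −78 °C. Aqueous work-up hydrolyses aldolate 10 to the free alcohol.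

Step 7
Reactants: 11 (3S)-3-(4-acetoxyphenyl)-1-[2,3-bis(tert-butyldimethylsilyloxy)-4-methoxy-5-(3-methylbut-2-enyl)phenyl]-3-hydroxypropan-1-one
Product: 12 (3S)-3-(4-acetoxyphenyl)-1-[2,3-dihydroxy-4-methoxy-5-(3-methylbut-2-enyl)phenyl]-3-hydroxypropan-1-one
Conditions: HF·pyridine, pyridine, THF, 0 °C, Ar; pH 7 buffer work-up
Reagents that add atoms: none
Why: Fluoride cleavage of aryl silyl ethers, which are far more labile than alkyl silyl ethers; pyridine-buffered HF is not basic enough to cleave the aryl acetate or start retro-aldol or E1cB dehydration, and not acidic enough to hydrate the prenyl group.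

Step 8
Reactants: 12 (3S)-3-(4-acetoxyphenyl)-1-[2,3-dihydroxy-4-methoxy-5-(3-methylbut-2-enyl)phenyl]-3-hydroxypropan-1-one
Product: 15 (2S)-2-(4-acetoxyphenyl)-5,6-dihydroxy-7-methoxy-8-(3-methylbut-2-enyl)chroman-4-one, via acyl ortho-quinone 13 (not isolated), via flavanone ortho-quinone 14 (not isolated)
Conditions: graphite anode, Pt cathode, divided cell, 0.1 M n-Bu4NBF4, MeCN/aq. NaOAc–AcOH buffer (pH 5) 9:1, 0 °C, Ar, constant potential at the first anodic wave of 12 until 12 is consumed (2–4 F/mol); then aq. Na2S2O4
Reagents that add atoms: none
Why: Proposed new method: at a graphite anode held at the first catechol wave, 12 should lose two electrons and two protons to give the 3-acyl-1,2-benzoquinone 13, well below the potentials at which the trisubstituted alkene, the acetoxyphenyl ring or the benzylic alcohol are oxidised. In 13 the ring carbon C8a is the β-carbon of both the C5 quinone carbonyl and the C4 ketone, and the side-chain hydroxyl adds to it in a 6-endo-trig oxa-Michael closure of ring C, after which loss of the C8a proton rearomatises ring A to the 5,6-catechol 15. Because the new alkoxy group para to O6 makes 15 easier to oxidise than 12, 15 is expected to be carried on (at the anode or by 13) to quinone 14, which the dithionite quench returns to 15. The closest known reaction type is anodic oxidation of catechols with in-cell 1,4-addition of oxygen, nitrogen and carbon nucleophiles to the ortho-quinone, including lactone closure by a tethered carboxylate; closure of a chromanone ring by a tethered secondary alcohol has not been shown. No stereocentre is created: the C–O bond made in the aldol is never broken, so the (S) configuration is carried into C2, and the weakly acidic medium keeps ring C from reopening by E1cB. The step needs attack at C8a in preference to hydration, ipso substitution at the methoxy-bearing C7, reversible hemiketal formation at C5 and tautomerisation of the prenyl-substituted quinone to a quinone methide. This is secured by the six-membered tether, by the double activation of C8a as the only unsubstituted ring carbon, and by a low water content, pH 5, 0 °C and a short residence before the reductive quench; a perchlorate-free electrolyte is chosen for safe concentration of the organic phase.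

Step 9
Reactants: 15 (2S)-2-(4-acetoxyphenyl)-5,6-dihydroxy-7-methoxy-8-(3-methylbut-2-enyl)chroman-4-one
Product: 16 (2S)-2-(4-acetoxyphenyl)-5-hydroxy-6,7-dimethoxy-8-(3-methylbut-2-enyl)chroman-4-one
Conditions: TMSCHN2 (1.5 equiv), MeOH/PhMe 1:3, 0 °C to rt, Ar; AcOH quench
Reagents that add atoms: trimethylsilyldiazomethane C[Si](C)(C)C=[N+]=[N-]
Why: O-Methylation of a phenol by diazomethane released in situ from trimethylsilyldiazomethane in methanol: the free 6-OH reacts, while the 5-OH is held in a six-membered hydrogen bond to the C4 carbonyl and is much less available; the 4'-oxygen is blocked as the acetate and the neutral medium cannot open ring C, so C2 is untouched.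

Step 10
Reactants: 16 (2S)-2-(4-acetoxyphenyl)-5-hydroxy-6,7-dimethoxy-8-(3-methylbut-2-enyl)chroman-4-one
Product: 17 (2S)-5-hydroxy-2-(4-hydroxyphenyl)-6,7-dimethoxy-8-(3-methylbut-2-enyl)chroman-4-one
Conditions: NH4OAc, MeOH/H2O 4:1, rt
Reagents that add atoms: none
Why: Neutral ammonium-acetate-mediated solvolysis of an aryl acetate, the only ester present; avoiding alkoxide or carbonate keeps the flavanone from E1cB ring-opening to the chalcone, the pathway by which C2 would racemise once the 4'-phenol is free.

## Compound list

1 | gallacetophenone (1-(2,3,4-trihydroxyphenyl)ethanone) | CC(=O)c1ccc(O)c(O)c1O | starting material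
2 | 3-chloro-3-methylbut-1-yne | CC(C)(Cl)C#C | starting material
3 | 1-[2,3-dihydroxy-4-(2-methylbut-3-yn-2-yloxy)phenyl]ethanone | CC(=O)c1ccc(OC(C)(C)C#C)c(O)c1O | intermediate
4 | 1-[2,3-dihydroxy-4-(2-methylbut-3-en-2-yloxy)phenyl]ethanone | CC(=O)c1ccc(OC(C)(C)C=C)c(O)c1O | intermediate
5 | 1-[2,3,4-trihydroxy-5-(3-methylbut-2-enyl)phenyl]ethanone | CC(=O)c1cc(CC=C(C)C)c(O)c(O)c1O | intermediate
6 | sodium 2,3-O-borate complex of 5 (cyclic dihydroxyborate across O2 and O3; formed in the flask) | [Na+].CC(=O)c1cc(CC=C(C)C)c(O)c2O[B-](O)(O)Oc12 | intermediate
7 | 1-[2,3-dihydroxy-4-methoxy-5-(3-methylbut-2-enyl)phenyl]ethanone | CC(=O)c1cc(CC=C(C)C)c(OC)c(O)c1O | intermediate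
8 | tert-butyl-[1-[2,3-bis(tert-butyldimethylsilyloxy)-4-methoxy-5-(3-methylbut-2-enyl)phenyl]ethenyloxy]dimethylsilane | C=C(O[Si](C)(C)C(C)(C)C)c1cc(CC=C(C)C)c(OC)c(O[Si](C)(C)C(C)(C)C)c1O[Si](C)(C)C(C)(C)C | intermediate
9 | 4-acetoxybenzaldehyde | CC(=O)Oc1ccc(C=O)cc1 | starting material
10 | (3S)-3-(4-acetoxyphenyl)-1-[2,3-bis(tert-butyldimethylsilyloxy)-4-methoxy-5-(3-methylbut-2-enyl)phenyl]-3-(trichlorosilyloxy)propan-1-one (formed in the flask) | O=C(C[C@H](O[Si](Cl)(Cl)Cl)c1ccc(OC(C)=O)cc1)c1cc(CC=C(C)C)c(OC)c(O[Si](C)(C)C(C)(C)C)c1O[Si](C)(C)C(C)(C)C | intermediate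
11 | (3S)-3-(4-acetoxyphenyl)-1-[2,3-bis(tert-butyldimethylsilyloxy)-4-methoxy-5-(3-methylbut-2-enyl)phenyl]-3-hydroxypropan-1-one | O=C(C[C@H](O)c1ccc(OC(C)=O)cc1)c1cc(CC=C(C)C)c(OC)c(O[Si](C)(C)C(C)(C)C)c1O[Si](C)(C)C(C)(C)C | intermediate
12 | (3S)-3-(4-acetoxyphenyl)-1-[2,3-dihydroxy-4-methoxy-5-(3-methylbut-2-enyl)phenyl]-3-hydroxypropan-1-one | Oc1c(O)c(C(=O)C[C@H](O)c2ccc(OC(C)=O)cc2)cc(CC=C(C)C)c1OC | intermediate
13 | 3-[(3S)-3-(4-acetoxyphenyl)-3-hydroxypropanoyl]-6-methoxy-5-(3-methylbut-2-enyl)cyclohexa-3,5-diene-1,2-dione (formed in the flask) | O=C1C(=O)C(C(=O)C[C@H](O)c2ccc(OC(C)=O)cc2)=CC(CC=C(C)C)=C1OC | intermediate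
14 | (2S)-2-(4-acetoxyphenyl)-7-methoxy-8-(3-methylbut-2-enyl)-2,3-dihydrochromene-4,5,6-trione (formed in the flask) | O=C1C(=O)C2=C(O[C@H](c3ccc(OC(C)=O)cc3)CC2=O)C(CC=C(C)C)=C1OC | intermediate
15 | (2S)-2-(4-acetoxyphenyl)-5,6-dihydroxy-7-methoxy-8-(3-methylbut-2-enyl)chroman-4-one | Oc1c(O)c2c(c(CC=C(C)C)c1OC)O[C@H](c1ccc(OC(C)=O)cc1)CC2=O | intermediate
16 | (2S)-2-(4-acetoxyphenyl)-5-hydroxy-6,7-dimethoxy-8-(3-methylbut-2-enyl)chroman-4-one | COc1c(O)c2c(c(CC=C(C)C)c1OC)O[C@H](c1ccc(OC(C)=O)cc1)CC2=O | intermediate
17 | (2S)-5-hydroxy-2-(4-hydroxyphenyl)-6,7-dimethoxy-8-(3-methylbut-2-enyl)chroman-4-one | COc1c(O)c2c(c(CC=C(C)C)c1OC)O[C@H](c1ccc(O)cc1)CC2=O | target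

## Step count and least certain steps

Total: 10 steps. Longest linear sequence: 10 steps (1 to 17); 9 enters at step 6.

Step 8 (key step). The most likely failures are capture of quinone 13 by water or its tautomerisation to a quinone methide through the benzylic prenyl CH2 before the alcohol closes, and breakdown of the over-oxidised quinone 14 (E1cB opening of ring C, hydrolysis at C7 or C8a) during the electrolysis; both stem from the high electrophilicity of fully substituted ortho-quinones. The fallback gives up the polarity reversal and uses known chemistry in which O1 is on C8a from the start. It sets out from 2 and comes back to the route at 17.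
- Commercial 1-(2-hydroxy-4,5,6-trimethoxyphenyl)ethanone F1 is O-alkylated with 2 (K2CO3, KI, copper iodide CuI cat., acetone, reflux) to 1-[2,3,4-trimethoxy-6-(2-methylbut-3-yn-2-yloxy)phenyl]ethanone F2.
- F2 is semi-hydrogenated over Pd/CaCO3–Pb(OAc)2 to 1-[2,3,4-trimethoxy-6-(2-methylbut-3-en-2-yloxy)phenyl]ethanone F3, and Claisen rearrangement at about 120 °C gives 1-[2-hydroxy-4,5,6-trimethoxy-3-(3-methylbut-2-enyl)phenyl]ethanone F4.
- Heating F4 with N,N-dimethylformamide dimethyl acetal gives (E)-3-(dimethylamino)-1-[2-hydroxy-4,5,6-trimethoxy-3-(3-methylbut-2-enyl)phenyl]prop-2-en-1-one F5, which on brief exposure to dilute HCl in CH2Cl2 should cyclise with loss of dimethylamine to 5,6,7-trimethoxy-8-(3-methylbut-2-enyl)chromen-4-one F6.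
- Enantioselective conjugate addition of 4-hydroxyphenylboronic acid F7 to F6 (Pd(OCOCF3)2, chiral tert-butyl pyridine–oxazoline ligand of the enantiomer leading to (2S), NH4PF6, H2O, ClCH2CH2Cl, 60 °C) should give (2S)-2-(4-hydroxyphenyl)-5,6,7-trimethoxy-8-(3-methylbut-2-enyl)chroman-4-one F8.
- BCl3 (CH2Cl2, −78 to 0 °C) should then remove only the methyl group on O5, through chelation to the C4 carbonyl, to give 17.

Step 6. The most likely failure is poor facial selectivity or sluggish addition, because the enol silane carries a bulky ortho silyloxy group that may disturb the open transition state. The fallback replaces catalyst control by reagent control through a closed boron transition state. It sets out from 7 and comes back at 11. Silylation of the two phenols only (TBSOTf 2.2 equiv, 2,6-lutidine, CH2Cl2, −78 °C) gives 1-[2,3-bis(tert-butyldimethylsilyloxy)-4-methoxy-5-(3-methylbut-2-enyl)phenyl]ethanone F9. F9 is enolised with chlorodiisopinocampheylborane (the antipode that gives Si-face addition) and Et3N in Et2O at −78 °C and treated in the same flask with 9; non-oxidative work-up with diethanolamine should give 11.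

Step 1. The most likely failure is loss of site selectivity (alkylation at O3 or twice) together with base- and copper-promoted autoxidation of the trihydroxyarene. The fallback replaces O-alkylation and rearrangement by direct C-alkylation. It sets out from 1 and comes back at 5, bypassing steps 1–3. Friedel–Crafts prenylation of 1 with 2-methylbut-3-en-2-ol and BF3·OEt2 in dioxane at rt should go to C5, the ring carbon ortho and para to hydroxyls and not adjacent to the acetyl group; acid-promoted chroman formation with the 4-OH would have to be accepted and separated.

Step 4. The most likely failure is methylation at O3 or double methylation if the borate masking is incomplete for this lipophilic substrate in the mixed solvent. The fallback over-methylates and then demethylates under chelation control. It sets out from 5 and comes back at 7. Exhaustive methylation (MeI, K2CO3, acetone, reflux) gives 1-[2,3,4-trimethoxy-5-(3-methylbut-2-enyl)phenyl]ethanone F10. BCl3 (2.5 equiv, CH2Cl2, −78 to 0 °C) should then cleave the 2-OMe through the carbonyl chelate and the 3-OMe through the neighbouring boron-bound oxygen, leaving the 4-OMe, to give 7.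

## Further compounds

F1 | step 8 | 1-(2-hydroxy-4,5,6-trimethoxyphenyl)ethanone | CC(=O)c1c(O)cc(OC)c(OC)c1OC
F2 | step 8 | 1-[2,3,4-trimethoxy-6-(2-methylbut-3-yn-2-yloxy)phenyl]ethanone | CC(=O)c1c(OC(C)(C)C#C)cc(OC)c(OC)c1OC
F3 | step 8 | 1-[2,3,4-trimethoxy-6-(2-methylbut-3-en-2-yloxy)phenyl]ethanone | CC(=O)c1c(OC(C)(C)C=C)cc(OC)c(OC)c1OC
F4 | step 8 | 1-[2-hydroxy-4,5,6-trimethoxy-3-(3-methylbut-2-enyl)phenyl]ethanone | CC(=O)c1c(O)c(CC=C(C)C)c(OC)c(OC)c1OC
F5 | step 8 | (E)-3-(dimethylamino)-1-[2-hydroxy-4,5,6-trimethoxy-3-(3-methylbut-2-enyl)phenyl]prop-2-en-1-one | CN(C)/C=C/C(=O)c1c(O)c(CC=C(C)C)c(OC)c(OC)c1OC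
F6 | step 8 | 5,6,7-trimethoxy-8-(3-methylbut-2-enyl)chromen-4-one | O=c1ccoc2c(CC=C(C)C)c(OC)c(OC)c(OC)c12
F7 | step 8 | 4-hydroxyphenylboronic acid | OB(O)c1ccc(O)cc1
F8 | step 8 | (2S)-2-(4-hydroxyphenyl)-5,6,7-trimethoxy-8-(3-methylbut-2-enyl)chroman-4-one | COc1c(OC)c2c(c(CC=C(C)C)c1OC)O[C@H](c1ccc(O)cc1)CC2=O
F9 | step 6 | 1-[2,3-bis(tert-butyldimethylsilyloxy)-4-methoxy-5-(3-methylbut-2-enyl)phenyl]ethanone | CC(=O)c1cc(CC=C(C)C)c(OC)c(O[Si](C)(C)C(C)(C)C)c1O[Si](C)(C)C(C)(C)C
F0 | step 1 | none | none
F10 | step 4 | 1-[2,3,4-trimethoxy-5-(3-methylbut-2-enyl)phenyl]ethanone | CC(=O)c1cc(CC=C(C)C)c(OC)c(OC)c1OC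
A1 | alternative 1 | 2-hydroxy-4,5,6-trimethoxybenzaldehyde | O=Cc1c(O)cc(OC)c(OC)c1OC
A2 | alternative 1 | 4-acetoxystyrene | CC(=O)Oc1ccc(C=C)cc1
A3 | alternative 1 | (2S,4S)-2-(4-acetoxyphenyl)-4,5,6,7-tetramethoxychroman (2,4-cis) | COc1c(OC)c2c(cc1OC)O[C@H](c1ccc(OC(C)=O)cc1)C[C@@H]2OC
A4 | alternative 2 | tert-butyl-[4-[(1S)-1-[2-[1-(tert-butyldimethylsilyloxy)ethenyl]-3,4,5-trimethoxy-6-(3-methylbut-2-enyl)phenoxy]prop-2-enyl]phenoxy]dimethylsilane | COc1c(OC)c(C(=C)O[Si](C)(C)C(C)(C)C)c(c(CC=C(C)C)c1OC)O[C@H](c1ccc(O[Si](C)(C)C(C)(C)C)cc1)C=C
A5 | alternative 2 | (2S)-4-(tert-butyldimethylsilyloxy)-2-[4-(tert-butyldimethylsilyloxy)phenyl]-5,6,7-trimethoxy-8-(3-methylbut-2-enyl)-2H-chromene | COc1c(OC)c2c(c(CC=C(C)C)c1OC)O[C@H](c1ccc(O[Si](C)(C)C(C)(C)C)cc1)C=C2O[Si](C)(C)C(C)(C)C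
A6 | alternative 3 | (3S)-3-(4-acetoxyphenyl)-3-[3,4,5-trimethoxy-2-(3-methylbut-2-enyl)phenoxy]propanoic acid | COc1cc(O[C@@H](CC(=O)O)c2ccc(OC(C)=O)cc2)c(CC=C(C)C)c(OC)c1OC
A7 | alternative 3 | (2S)-2-(4-acetoxyphenyl)-5,6,7-trimethoxy-8-(3-methylbut-2-enyl)chroman-4-one | COc1c(OC)c2c(c(CC=C(C)C)c1OC)O[C@H](c1ccc(OC(C)=O)cc1)CC2=O
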